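Remark: positions are numbered as in the 1,4-naphthoquinone of the target (C1 carbonyl next to C2 with the side chain, C3–OH, C4 carbonyl; ring A = C4a, C5–C8, C8a). The side-chain oxygen is carried as the acetate of the target from step 2 onward; this is assumed to be an admissible protecting group for the precursor and the product of the key step.

## Structural features

The target is a bicyclic 1,4-naphthoquinone in which the benzenoid ring A (C4a, C5, C6, C7, C8, C8a) is fused through the C4a–C8a bond to the quinone ring B (C1(=O), C2, C3, C4(=O)). Ring A carries methoxy groups at C5, C7 and C8 and a single hydrogen at C6. Ring B carries a free hydroxyl at C3 (a vinylogous carboxylic acid) and, at C2, a three-carbon chain whose middle carbon is the only stereocentre, (S)-configured and acetylated, so no stereocentres stand next to each other. The fragile groups are the secondary acetate, the hydroxyquinone and the quinone itself. The acetate is base-labile and sits β to a quinone-activated CH2, so it can be lost by E1cB elimination through the quinone methide tautomer. The hydroxyquinone is acidic, chelating and easily O-alkylated or O-acylated, and the quinone is sensitive to reductants and nucleophiles. The real difficulty is regiochemical: both rings are unsymmetrical, the C6 hydrogen must lie on the same side as the C3 oxygen (the C4/C5 side), and four oxygens must be told apart, three as methyl ethers and one free. The key step exploits the fact that the sequence C5(O)–C6(H)–C7(O)–C8(O) of ring A is the sequence of oxygen and hydrogen along the four carbons of the bis(silyl) dienol ether 11 made from 9. Ring A can therefore be grown onto the C4a=C8a bond of a benzoquinone that already holds the C2 chain and the C3 oxygen. The stereocentre is taken from the chiral pool and lies one carbon away from the ring, so no step needs to create or control it.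

## Logic of the disconnections

15 ⇒ 14. The O–CH3 bond at C3 is the last one cut. A free C3–OH would be methylated with the phenols and would quench the diene, whereas as a methyl ether the same oxygen polarizes ring B for the key step. The gain is that all four oxygens are methyl ethers until the end and the acetate is already in place. The demand is a cleavage of one O–CH3 bond out of four without touching the ester; the C3 ether is the only one whose oxygen leaves as the anion of a vinylogous carboxylic acid, so an SN2 demethylation by halide should find it.

14 ⇒ 13. The O–CH3 bonds at C5 and C7 are cut, because the ring construction delivers these two oxygens as phenols while C8 and C3 arrive methylated. The forward step must methylate a hydrogen-bonded peri-phenol without a soluble base that could saponify or eliminate the acetate.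

13 ⇒ 8 + 11. The bonds C4a–C5 and C8–C8a are cut and ring A is removed. A bicyclic, pentasubstituted quinone becomes a monocyclic quinone and an acyclic four-carbon unit that brings all three ring-A oxygens and the C6 hydrogen. The forward step must add to the correct alkene of 8 with the correct orientation and aromatize without losing the C8 oxygen. This is why 8 carries bromine on the carbon next to the C4 carbonyl: it reinforces the polarization by the C3 methoxy group and leaves as HBr together with the C8a hydrogen.

11 ⇒ 10 ⇒ 9. The two O–Si bonds are cut in turn. The diene is the doubly enolized, doubly silylated form of a commercial β-keto ester, so only two silylations are needed; it is moisture-sensitive and must be used fresh.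

8 ⇒ 6 (through 7). The C–Br bond is cut. Bromine is introduced by addition to the only disubstituted alkene of 6 and loss of HBr. The demand is that the bromine stays on the carbon next to the carbonyl flanked by C–OMe, which is the expected outcome of an E1cB elimination, because that carbonyl is not weakened as a vinylogous ester and makes its α-proton the more acidic one.

6 ⇒ 5. The two quinone carbonyls are traced back to the para pair of methyl ethers; the third methyl ether survives as the C3 methoxy group. The forward oxidative demethylation must choose the para pair and leave the side chain alone. This is a further reason for the acetate, which is inert to tetravalent cerium in aqueous acid and to the HBr set free later.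

5 ⇒ 4 ⇒ 3 + 2, and 3 ⇒ 1. After removal of the acetyl group the bond between the ring carbon and the side-chain CH2 is cut. This gives the chiral-pool epoxide 2 and the aryllithium 3, available from 1 by lithiation at the only C–H flanked by two methoxy groups. The epoxide must be opened at its CH2 terminus so that the stereocentre is carried over untouched.

## Other disconnections considered

Alternative 1: The cut is C1–C2 of ring B. In the forward step NaOMe opens the lactone of the 3-alkylidene isochromane-1,4-dione A2; the released aryl 1,2-diketone carries an ortho methyl ester, and its enolate closes ring B by a Dieckmann-type acylation to give A1.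
- In its favour: A1 already has the three ring-A methyl ethers and the free C3–OH, so no phenol methylation and no unmasking at C3 follow the key step. On this point it is better than the chosen plan. The positions of all substituents are fixed by connectivity and not by directing effects, which is equal or better.
- Against it: the difficulty moves into A2, a hexasubstituted benzene with two adjacent carbonyl functions plus a stereodefined side-chain partner. The key step builds nothing of ring A, so the 5,7,8-pattern must be made separately. Methoxide excludes the acetate, so a silyl ether has to be exchanged afterwards, ending with an acylation beside a free acidic enol.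
- Comparison: on structure the chosen plan assembles ring A and its oxygens from one acyclic reagent; on mechanism the anionic ring closure is probably the more predictable step; on step economy Alternative 1 is expected to be longer because of A2.

Alternative 2: The cuts are C4–C4a and C1–C8a. In the forward step the 2-silyloxy-3-alkyl diene A5 adds thermally to the unsubstituted alkene of the methoxyquinone A4 and gives the cis-fused ene-dione A3.
- In its favour: the dienophile is cheap and no halogenation is needed, which is better than the chosen plan. The stereocentre again comes from the chiral pool (equal), and the ring-fusion stereocentres of A3 do not matter because they are erased later.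
- Against it: the orientation depends on one remote methoxy group acting on an unsymmetrical diene, a weaker control than bromine and methoxy acting together. A3 is far below the oxidation level of the target: ring A must be enolized and methylated, and C1 and C4 of ring B must both be oxidized to carbonyls. A5 also needs its own multi-step synthesis.
- Comparison: on structure it forms ring B, the ring that is simple to buy, and leaves the redox work for later; on mechanism both plans are [4+2] additions to quinones, the chosen one with the better-defined polarization; on step economy the chosen plan should be clearly shorter.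

Alternative 3: The cut is C1–C8a. In the forward step the 4-aryl-4-hydroxycyclobutenone A7 is heated in p-xylene. A 4π ring opening gives an aryl vinylketene, a 6π closure joins the ketene carbon to the arene, and tautomerization gives the hydroquinone A6 (a Moore-type ring expansion).
- In its favour: every substituent position is fixed by bonds made before the key step, so no directing effect is needed; this is better than the chosen plan. It is convergent, and ring A comes from a commercial trimethoxyarene (equal).
- Against it: the side chain must be attached to a squaric-ester-derived ring as a carbon nucleophile with an oxygen in the β-position, and such organolithium or Grignard reagents tend to β-eliminate. An indirect introduction would cost steps or the chiral-pool advantage. A6 must still be oxidized to the quinone, its isopropyl vinylogous ester must be cleaved (the same problem as the C3 methyl ether, equal), and the silyl ether must be changed into the acetate.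
- Comparison: on structure and mechanism it is the most rigorous of the four plans; on step economy it is expected to be equal at best and probably longer than the chosen plan.

Key step: step 7

## Route

Step 1
Reactants: 1 1,2,4-trimethoxybenzene; 2 (S)-propylene oxide ((S)-2-methyloxirane)
Product: 4 (S)-1-(2,3,6-trimethoxyphenyl)propan-2-ol, via 2,3,6-trimethoxyphenyllithium 3 (not isolated)
Conditions: n-BuLi, THF, 0 °C → rt; then 2, BF3·OEt2, −78 °C; H2O
Reagents that add atoms: none
Why: Directed ortho-lithiation occurs at the C–H flanked by two methoxy groups, and the aryllithium opens the BF3-activated epoxide by SN2 attack at the unsubstituted CH2; the stereocentre of 2 is not touched and appears as (S) in 4.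

Step 2
Reactants: 4 (S)-1-(2,3,6-trimethoxyphenyl)propan-2-ol
Product: 5 (S)-1-(2,3,6-trimethoxyphenyl)propan-2-yl acetate
Conditions: Ac2O, pyridine, DMAP (cat.), CH2Cl2, rt
Reagents that add atoms: acetic anhydride CC(=O)OC(C)=O
Why: Standard nucleophile-catalysed O-acetylation of a secondary alcohol with retention at carbon; the ester installed here is the one the target needs and also serves as the protecting group for all later steps.

Step 3
Reactants: 5 (S)-1-(2,3,6-trimethoxyphenyl)propan-2-yl acetate
Product: 6 2-methoxy-3-[(S)-2-acetoxypropyl]-1,4-benzoquinone
Conditions: (NH4)2Ce(NO3)6, MeCN/H2O, 0 °C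
Reagents that add atoms: water O
Why: Oxidative demethylation of a 1,4-dimethoxyarene by tetravalent cerium should convert the para pair of methyl ethers into the para-quinone and leave the third methoxy group as the vinylogous ester; the acetate is inert to the acidic oxidant.

Step 4
Reactants: 6 2-methoxy-3-[(S)-2-acetoxypropyl]-1,4-benzoquinone
Product: 8 2-bromo-6-methoxy-5-[(S)-2-acetoxypropyl]-1,4-benzoquinone, via trans-dibromide 7 (not isolated)
Conditions: Br2, CH2Cl2, 0 °C; then Et3N (1.05 equiv), 0 °C
Reagents that add atoms: bromine BrBr
Why: Bromine adds to the only disubstituted alkene, and E1cB dehydrobromination removes the more acidic proton, the one α to the carbonyl flanked by C–OMe (the carbonyl not weakened as a vinylogous ester), with loss of the β-bromide; bromine should therefore stay on the carbon next to that carbonyl, as the key step requires, and only one equivalent of amine is used at 0 °C so that the acetoxy group is not eliminated.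

Step 5
Reactants: 9 methyl 4-methoxyacetoacetate
Product: 10 methyl 4-methoxy-3-(trimethylsilyloxy)but-2-enoate
Conditions: TMSCl, Et3N, hexane, rt
Reagents that add atoms: chlorotrimethylsilane C[Si](C)(C)Cl
Why: O-Silylation of the enolizable β-keto ester gives the conjugated silyl enol ether; its alkene geometry is immaterial because it is lost in the next deprotonation.

Step 6
Reactants: 10 methyl 4-methoxy-3-(trimethylsilyloxy)but-2-enoate
Product: 11 1,4-dimethoxy-1,3-bis(trimethylsilyloxy)buta-1,3-diene
Conditions: LiN(iPr)2, THF, −78 °C; TMSCl, −78 °C → rt
Reagents that add atoms: chlorotrimethylsilane C[Si](C)(C)Cl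
Why: γ-Deprotonation at the methoxy-bearing CH2 gives the extended ester dienolate, which is silylated on the ester oxygen to the ketene silyl acetal; this is the usual two-stage preparation of 1-alkoxy-1,3-bis(silyloxy)butadienes, and the product is used crude because it hydrolyses readily.

Step 7
Reactants: 8 2-bromo-6-methoxy-5-[(S)-2-acetoxypropyl]-1,4-benzoquinone; 11 1,4-dimethoxy-1,3-bis(trimethylsilyloxy)buta-1,3-diene
Product: 13 5,7-dihydroxy-3,8-dimethoxy-2-[(S)-2-acetoxypropyl]-1,4-naphthoquinone, via cis-fused cycloadduct 12 (not isolated)
Conditions: 11 (2 equiv), CH2Cl2, −40 °C → rt; then 1 M HCl, THF, rt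
Reagents that add atoms: none
Why: This is a normal-electron-demand, strongly asynchronous Diels–Alder reaction between the electron-rich diene 11 and the bromine-bearing C4a=C8a bond of 8; the closest known type is the cycloaddition of halobenzoquinones with 1-alkoxy-1,3-bis(silyloxy)butadienes followed by aromatization. Ring A, a six-membered carbocycle, is closed by this intermolecular [4+2] addition, which forms C8–C8a and C4a–C5 in one operation and gives 12. The selectivity needed is regiochemical: the C3 methoxy group makes the C1 carbonyl a vinylogous ester, so the C4 carbonyl is the stronger acceptor with C8a as its β-carbon, and the bromine on C4a polarizes the same alkene in the same sense, so the methoxy-bearing nucleophilic terminus of 11 should bond to C8a and the ketene acetal carbon to C4a. The other quinone alkene is tetrasubstituted and donor-substituted and should not compete. Loss of HBr across C4a–C8a restores the quinone and removes the C8a hydrogen, which protects the C8 methoxy group from β-elimination; 1,4-loss of methanol (C5–OMe with C8–H) then aromatizes ring A, and the acid work-up cleaves the silyl ethers to the C5 and C7 phenols. No stereocentre is created in 13: the sp3 centres of 12 are transient and uncontrolled, the side-chain stereocentre is not involved, and the acetate is inert to the neutral diene and to brief contact with dilute acid.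

Step 8
Reactants: 13 5,7-dihydroxy-3,8-dimethoxy-2-[(S)-2-acetoxypropyl]-1,4-naphthoquinone
Product: 14 3,5,7,8-tetramethoxy-2-[(S)-2-acetoxypropyl]-1,4-naphthoquinone
Conditions: MeI (excess), Ag2O, CHCl3, rt → 40 °C, dark
Reagents that add atoms: iodomethane CI
Why: Purdie methylation is a neutral, silver-assisted O-alkylation that should also methylate the hydrogen-bonded C5 phenol; no soluble base is present, so the acetate and the base-sensitive CH2–CH(OAc) unit should survive.

Step 9
Reactants: 14 3,5,7,8-tetramethoxy-2-[(S)-2-acetoxypropyl]-1,4-naphthoquinone
Product: 15 3-hydroxy-5,7,8-trimethoxy-2-[(S)-2-acetoxypropyl]-1,4-naphthoquinone (the target)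
Conditions: LiCl (5 equiv), DMSO, 60 °C; then 1 M HCl
Reagents that add atoms: none
Why: This is the halide SN2 O-demethylation used for vinylogous methyl esters such as methyl tetronates: chloride attacks the C3 methyl group because the departing 3-oxidoquinone is the anion of a vinylogous carboxylic acid. The three aryl methyl ethers are much poorer leaving groups and the secondary acetate offers no comparable SN2 site, and because no hydroxide is present the ester and the (S) stereocentre should remain untouched.

## Compound list

1 | 1,2,4-trimethoxybenzene | COc1ccc(OC)c(OC)c1 | starting material
2 | (S)-propylene oxide ((S)-2-methyloxirane) | C[C@H]1CO1 | starting material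
3 | 2,3,6-trimethoxyphenyllithium | [Li]c1c(OC)ccc(OC)c1OC | intermediate (not isolated)
4 | (S)-1-(2,3,6-trimethoxyphenyl)propan-2-ol | COc1ccc(OC)c(C[C@H](C)O)c1OC | intermediate
5 | (S)-1-(2,3,6-trimethoxyphenyl)propan-2-yl acetate | COc1ccc(OC)c(C[C@H](C)OC(C)=O)c1OC | intermediate
6 | 2-methoxy-3-[(S)-2-acetoxypropyl]-1,4-benzoquinone | COC1=C(C[C@H](C)OC(C)=O)C(=O)C=CC1=O | intermediate
7 | trans-5,6-dibromo-2-methoxy-3-[(S)-2-acetoxypropyl]cyclohex-2-ene-1,4-dione (both trans diastereomers; ring stereocentres not defined, erased in the elimination) | COC1=C(C[C@H](C)OC(C)=O)C(=O)C(Br)C(Br)C1=O | intermediate (not isolated)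
8 | 2-bromo-6-methoxy-5-[(S)-2-acetoxypropyl]-1,4-benzoquinone | O=C1C(Br)=CC(=O)C(C[C@H](C)OC(C)=O)=C1OC | intermediate
9 | methyl 4-methoxyacetoacetate | COCC(=O)CC(=O)OC | starting material
10 | methyl 4-methoxy-3-(trimethylsilyloxy)but-2-enoate (alkene geometry not defined) | COCC(O[Si](C)(C)C)=CC(=O)OC | intermediate
11 | 1,4-dimethoxy-1,3-bis(trimethylsilyloxy)buta-1,3-diene (alkene geometries not defined) | COC=C(O[Si](C)(C)C)C=C(OC)O[Si](C)(C)C | intermediate
12 | 4a-bromo-3,5,8-trimethoxy-5,7-bis(trimethylsilyloxy)-2-[(S)-2-acetoxypropyl]-4a,5,8,8a-tetrahydronaphthalene-1,4-dione (cis-fused; ring stereocentres not defined, erased in the aromatization) | COC1=C(C[C@H](C)OC(C)=O)C(=O)C2C(OC)C(O[Si](C)(C)C)=CC(OC)(O[Si](C)(C)C)C2(Br)C1=O | intermediate (not isolated)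
13 | 5,7-dihydroxy-3,8-dimethoxy-2-[(S)-2-acetoxypropyl]-1,4-naphthoquinone | COc1c(O)cc(O)c2c1C(=O)C(C[C@H](C)OC(C)=O)=C(OC)C2=O | intermediate
14 | 3,5,7,8-tetramethoxy-2-[(S)-2-acetoxypropyl]-1,4-naphthoquinone | COc1cc(OC)c2c(c1OC)C(=O)C(C[C@H](C)OC(C)=O)=C(OC)C2=O | intermediate
15 | 3-hydroxy-5,7,8-trimethoxy-2-[(S)-2-acetoxypropyl]-1,4-naphthoquinone | COc1cc(OC)c2c(c1OC)C(=O)C(C[C@H](C)OC(C)=O)=C(O)C2=O | target

## Step count and least certain steps

Total step count: 9. Longest linear sequence: 7 (steps 1, 2, 3, 4, 7, 8, 9); steps 5 and 6 form the two-step branch to the diene.

Step 7 (key step).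
- What may go wrong: decomposition of the doubly silylated diene by the liberated HBr or by moisture before it has added; leakage of the orientation; aromatization by loss of the silyloxy group at C5 in place of the methoxy group. The last is harmless, because step 8 methylates whatever phenols remain to the same 14.
- Fallback: it sets out from 9 and 8 and returns at 14. It replaces the doubly silylated ketene acetal by a sturdier vinylogous ketene acetal that brings the C7 oxygen already methylated. 9 is converted with HC(OMe)3 and catalytic acid into methyl 3,4-dimethoxybut-2-enoate F1; γ-deprotonation with LiN(iPr)2 and silylation with TMSCl gives 1,3,4-trimethoxy-1-(trimethylsilyloxy)buta-1,3-diene F2; cycloaddition with 8 and the same loss of HBr and methanol should give 5-hydroxy-3,7,8-trimethoxy-2-[(S)-2-acetoxypropyl]-1,4-naphthoquinone F3, in which only the peri-phenol has to be methylated (MeI, Ag2O) to reach 14.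

Step 9.
- What may go wrong: incomplete selectivity among the four methyl ethers at the temperature needed (further demethylation at C7 or C5), or slow reaction.
- Fallback: it sets out from 14 and returns at 15, giving up selectivity in the cleavage and restoring the ester afterwards. LiOH in THF/H2O at 0 °C → rt replaces the C3 methoxy group by addition–elimination, which only the quinone vinylogous ester can undergo, and also saponifies the acetate, giving 3-hydroxy-2-[(S)-2-hydroxypropyl]-5,7,8-trimethoxy-1,4-naphthoquinone F4. The temperature is kept low so that the acetoxy group is not lost through the quinone methide before the C3 oxido group has formed. Ac2O/pyridine then gives 3-acetoxy-2-[(S)-2-acetoxypropyl]-5,7,8-trimethoxy-1,4-naphthoquinone F5, whose quinonyl acetate, an activated ester of an acidic enol, is cleaved selectively by aqueous NaHCO3 in MeOH to give 15.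

Step 4.
- What may go wrong: erosion of the regiochemistry of the HBr loss, or amine-induced elimination of acetic acid from the side chain through the quinone methide tautomer.
- Fallback: it sets out from 11 and returns at 14, fixing the halogen position by synthesis and attaching the side chain last. 5-Bromovanillin F6 undergoes Dakin oxidation (H2O2, NaOH) to 2-bromo-6-methoxybenzene-1,4-diol F7, which is oxidized with (NH4)2Ce(NO3)6 to 2-bromo-6-methoxy-1,4-benzoquinone F8. Cycloaddition with 11 under the conditions of step 7 should give 5,7-dihydroxy-3,8-dimethoxy-1,4-naphthoquinone F9 (numbered as in the target, C2 unsubstituted), and MeI/Ag2O gives 3,5,7,8-tetramethoxy-1,4-naphthoquinone F10. The side chain is then attached at the free C2–H by a Minisci-type silver-catalysed decarboxylative radical alkylation (AgNO3 cat., (NH4)2S2O8, MeCN/H2O, 65 °C) with (S)-3-acetoxybutanoic acid F11, whose stereocentre lies next to the radical carbon and is not involved; this gives 14.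

Step 1.
- What may go wrong: sluggish opening of the epoxide by an aryllithium with two ortho substituents, or competing opening by bromide or chloride traces and by residual butyllithium.
- Fallback: it sets out from 3 and returns at 4, building the carbinol by reduction. 3 is alkylated with allyl bromide to 2-allyl-1,3,4-trimethoxybenzene F12; oxidation of the terminal alkene with PdCl2/CuCl/O2 in DMF/H2O gives 1-(2,3,6-trimethoxyphenyl)propan-2-one F13; enantioselective reduction with an (S)-selective alcohol dehydrogenase (isopropanol as the hydride source) should give 4.

## Further compounds

F1 | step 7 | methyl 3,4-dimethoxybut-2-enoate (alkene geometry not defined) | COCC(OC)=CC(=O)OC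
F2 | step 7 | 1,3,4-trimethoxy-1-(trimethylsilyloxy)buta-1,3-diene (alkene geometries not defined) | COC=C(OC)C=C(OC)O[Si](C)(C)C
F3 | step 7 | 5-hydroxy-3,7,8-trimethoxy-2-[(S)-2-acetoxypropyl]-1,4-naphthoquinone | COc1cc(O)c2c(c1OC)C(=O)C(C[C@H](C)OC(C)=O)=C(OC)C2=O
F4 | step 9 | 3-hydroxy-2-[(S)-2-hydroxypropyl]-5,7,8-trimethoxy-1,4-naphthoquinone | COc1cc(OC)c2c(c1OC)C(=O)C(C[C@H](C)O)=C(O)C2=O
F5 | step 9 | 3-acetoxy-2-[(S)-2-acetoxypropyl]-5,7,8-trimethoxy-1,4-naphthoquinone | COc1cc(OC)c2c(c1OC)C(=O)C(C[C@H](C)OC(C)=O)=C(OC(C)=O)C2=O
F6 | step 4 | 5-bromovanillin (3-bromo-4-hydroxy-5-methoxybenzaldehyde) | COc1cc(C=O)cc(Br)c1O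
F7 | step 4 | 2-bromo-6-methoxybenzene-1,4-diol | COc1cc(O)cc(Br)c1O
F8 | step 4 | 2-bromo-6-methoxy-1,4-benzoquinone | COC1=CC(=O)C=C(Br)C1=O
F9 | step 4 | 5,7-dihydroxy-3,8-dimethoxy-1,4-naphthoquinone (numbered as in the target) | COc1c(O)cc(O)c2c1C(=O)C=C(OC)C2=O
F10 | step 4 | 3,5,7,8-tetramethoxy-1,4-naphthoquinone (numbered as in the target) | COc1cc(OC)c2c(c1OC)C(=O)C=C(OC)C2=O
F11 | step 4 | (S)-3-acetoxybutanoic acid | OC(=O)C[C@H](C)OC(C)=O
F12 | step 1 | 2-allyl-1,3,4-trimethoxybenzene | C=CCc1c(OC)ccc(OC)c1OC
F13 | step 1 | 1-(2,3,6-trimethoxyphenyl)propan-2-one | CC(=O)Cc1c(OC)ccc(OC)c1OC
A1 | alternative 1 | 3-hydroxy-5,7,8-trimethoxy-2-[(S)-2-(tert-butyldimethylsilyloxy)propyl]-1,4-naphthoquinone | COc1cc(OC)c2c(c1OC)C(=O)C(C[C@H](C)O[Si](C)(C)C(C)(C)C)=C(O)C2=O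
A2 | alternative 1 | 3-[(S)-3-(tert-butyldimethylsilyloxy)butylidene]-5,7,8-trimethoxyisochromane-1,4-dione (alkene geometry not defined) | COc1cc(OC)c2c(c1OC)C(=O)OC(=CC[C@H](C)O[Si](C)(C)C(C)(C)C)C2=O
A3 | alternative 2 | cis-2-methoxy-6-(tert-butyldimethylsilyloxy)-7-[(S)-2-(tert-butyldimethylsilyloxy)propyl]-4a,5,8,8a-tetrahydronaphthalene-1,4-dione (one cis-fused diastereomer shown) | COC1=CC(=O)[C@H]2CC(O[Si](C)(C)C(C)(C)C)=C(C[C@H](C)O[Si](C)(C)C(C)(C)C)C[C@H]2C1=O
A4 | alternative 2 | 2-methoxy-1,4-benzoquinone | COC1=CC(=O)C=CC1=O
A5 | alternative 2 | 2-(tert-butyldimethylsilyloxy)-3-[(S)-2-(tert-butyldimethylsilyloxy)propyl]buta-1,3-diene | C=C(O[Si](C)(C)C(C)(C)C)C(=C)C[C@H](C)O[Si](C)(C)C(C)(C)C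
A6 | alternative 3 | 3-isopropoxy-5,7,8-trimethoxy-2-[(S)-2-(tert-butyldimethylsilyloxy)propyl]naphthalene-1,4-diol | COc1cc(OC)c2c(O)c(OC(C)C)c(C[C@H](C)O[Si](C)(C)C(C)(C)C)c(O)c2c1OC
A7 | alternative 3 | 4-hydroxy-3-isopropoxy-2-[(S)-2-(tert-butyldimethylsilyloxy)propyl]-4-(2,4,5-trimethoxyphenyl)cyclobut-2-en-1-one (carbinol configuration not defined) | COc1cc(OC)c(cc1OC)C1(O)C(OC(C)C)=C(C[C@H](C)O[Si](C)(C)C(C)(C)C)C1=O
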